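**Retrosynthetic overview**
1. Bongardol is the octacosanoate (C28, montanate) ester of tyrosol. The only strategic disconnection is the ester C(acyl)–O bond.
2. This gives two commercial building blocks: octacosanoic acid and tyrosol.
3. No rings are formed; the single benzene ring is bought intact in tyrosol.
4. The only selectivity issue is primary aliphatic OH versus phenolic OH, solved by acid-catalysed (Fischer) esterification, which does not acylate phenols.

Assumption: the target has no stereocentres (it is achiral), so the "single enantiomer" requirement is met automatically; octacosanoic acid and tyrosol are taken as catalogue chemicals.

**Route**

Step 1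
Reactants: **1** octacosanoic acid (montanic acid, CH3(CH2)26CO2H), 1.0 equiv; **2** tyrosol (4-(2-hydroxyethyl)phenol), 1.5–2.0 equiv
Product: **3** Bongardol, 2-(4-hydroxyphenyl)ethyl octacosanoate (C36H64O3, MW 544.9)
Conditions: p-TsOH·H2O (5–10 mol %), toluene, reflux, Dean–Stark, 8–16 h. Cool so the product precipitates, filter, wash with cold MeOH (removes excess tyrosol and TsOH), then recrystallise from hot acetone or pass through a short silica plug in warm CH2Cl2.
Reagents that add atoms: none beyond reactants **1** and **2** (p-TsOH is catalytic; water is lost).
Why: Fischer esterification. Under acid-catalysed equilibrium conditions the primary aliphatic alcohol is esterified, while the weakly nucleophilic phenol is not (aryl ester formation is unfavourable). Azeotropic water removal and excess of the water/MeOH-soluble tyrosol drive the waxy acid to full conversion. Both partners are molten or soluble in toluene at 110 °C. No stereocentre is created.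

Checks on the route: the atom balance is C28H56O2 + C8H10O2 → C36H64O3 + H2O, and the product is the target (C28 acyl chain, O–CH2CH2–aryl linker, para free phenol). The saturated chain, the ester and the phenol all tolerate catalytic TsOH in toluene. There are no stereocentres to set or scramble.

**Compound list**
1 | octacosanoic acid (montanic acid) | CCCCCCCCCCCCCCCCCCCCCCCCCCCC(=O)O | starting material
2 | tyrosol, 4-(2-hydroxyethyl)phenol | OCCc1ccc(O)cc1 | starting material
3 | Bongardol, 2-(4-hydroxyphenyl)ethyl octacosanoate | CCCCCCCCCCCCCCCCCCCCCCCCCCCC(=O)OCCc1ccc(O)cc1 | target

**Totals**
Total step count: 1
Longest linear sequence: 1 step

**Most likely failures and fallbacks**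
The route has only one step, so these are its three most likely failure modes, each with a fallback that changes the approach.

1. Incomplete conversion, leaving C28 acid that co-crystallises with the waxy product.
 Fallback: Mitsunobu esterification of **1** with **2** (PPh3, DIAD, THF, 40 °C). The alcohol carbon is activated instead of the acyl carbon, and the carboxylic acid (pKa about 5) is alkylated in preference to the phenol (pKa about 10).

2. Loss of chemoselectivity or acid-mediated side reactions of the free phenol/tyrosol (aryl ester, diester, coloured oligomers).
 Fallback: a two-step protecting-group route. Couple **1** with commercial 2-(4-benzyloxyphenyl)ethanol (EDC·HCl, DMAP, warm CH2Cl2/CHCl3, Steglich), then remove the benzyl group with H2, Pd/C in THF/EtOAc. The saturated chain and the ester are inert to hydrogenolysis.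

3. Hot-acid conditions or work-up proving impractical (emulsions, difficult purification of the wax).
 Fallback: enzymatic acylation with immobilised Candida antarctica lipase B (Novozym 435), toluene/2-methyl-2-butanol, 65 °C, 4 Å MS, using **1** or its vinyl/methyl ester. The lipase acylates only the primary alcohol under neutral conditions and is removed by filtration.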